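**Plan**
- Numbering: ring C1 (side chain), C2, C3 (Cl), C4 (CH3, OH), C5 (OAc), C6 (O-angeloyl); chain C7 (=C14H2), C8 (O-angeloyl), C9, C10 (OH), C11 (CMe2OH).
- Retrosynthesis cuts, in order: the three ester C–O bonds and the ketal; C3–Cl and the C3/C4 oxirane; C8–C9 (aldol); C7=C14 (methylenation); C6–O (Baeyer–Villiger, from C6–C8); finally C1–C2 and C5–C6 ([4+2]).
- Forward: cyclobut-2-enone and a 1-silyloxy-2-methyldiene give the only carbocycle, a cyclohexene cis-fused to a cyclobutanone. Ring expansion to the γ-lactone, opening and α-methylenation follow; the C9–C11 ketone is joined at C8 by a boron aldol and reduced 1,3-syn; acylations, directed epoxidation and chloride opening finish.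
- Enabling feature: the contiguous all-cis C5–O / C6–O / C1–C7 triad beside C3=C4(CH3) is a cyclohexene cis-fused to a four-membered ketone whose C6–C8 bond is a latent C6–O bond.
- Stereochemistry: C1, C5, C6 from the endo, catalyst-controlled cycloaddition (C6–O by retentive migration); C8 from a reagent-controlled aldol; C10 from C8 by chelate-controlled reduction; C3 and C4 from hydroxyl-directed epoxidation and anti (diaxial) opening.

Key step: step 4

Assumption (chemistry): the facial sense of the two reagent-controlled events (cycloaddition in step 4, boron aldol in step 11) is assigned from the accepted transition-state models; if either model mispredicts, the antipodal catalyst or reagent is used and the route is otherwise unchanged.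

**Step 1**
Reactants: 1 3-oxocyclobutane-1-carboxylic acid
Product: 2 3-bromocyclobutan-1-one
Conditions: HgO, Br2, MgSO4, CH2Cl2, reflux
Reagents that add atoms: bromine BrBr
Why: Cristol–Firth variant of the Hunsdiecker bromodecarboxylation, a radical chain process that tolerates the ketone and is a known preparation of this β-bromo ketone; no stereocentre is involved.

**Step 2**
Reactants: 2 3-bromocyclobutan-1-one
Product: 3 cyclobut-2-en-1-one
Conditions: n-Bu3N, neat, rt; distilled under reduced pressure into a trap at −78 °C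
Reagents that add atoms: none
Why: base-mediated 1,2-elimination (E1cB) of HBr from the β-bromo ketone with a non-nucleophilic tertiary amine; distilling the volatile enone away from the salt limits its oligomerisation.

**Step 3**
Reactants: 4 (E)-2-methylbut-2-enal (tiglaldehyde)
Product: 5 (E)-1-(tert-butyldimethylsilyloxy)-2-methylbuta-1,3-diene
Conditions: TBSOTf, Et3N, Et2O, 0 °C → rt
Reagents that add atoms: tert-butyldimethylsilyl trifluoromethanesulfonate CC(C)(C)[Si](C)(C)OS(=O)(=O)C(F)(F)F
Why: soft enolisation (O-silylation, then γ-deprotonation by Et3N) converts the enal into its silyl dienol ether; reaction through the s-trans conformer places oxygen trans to the vinyl group and so gives the (1E) diene.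

**Step 4**
Reactants: 3 cyclobut-2-en-1-one; 5 (E)-1-(tert-butyldimethylsilyloxy)-2-methylbuta-1,3-diene
Product: 6 (1R,5S,6S)-5-(tert-butyldimethylsilyloxy)-4-methylbicyclo[4.2.0]oct-3-en-7-one
Conditions: (R)-oxazaborolidinium triflimide [C24H25BNO][N(SO2CF3)2] (from (R)-α,α-diphenylprolinol and (o-TolBO)3, then HNTf2; 20 mol%), CH2Cl2, −78 °C
Reagents that add atoms: none
Why: The oxazaborolidinium cation binds the cyclobutenone carbonyl on the alkene side (α-C–H···O contact) and lowers the LUMO of the strained enone, which then undergoes a concerted, asynchronous, suprafacial [4+2] cycloaddition with the s-cis silyloxy diene, forming C1–C2 and C5–C6. The closest known reaction types are oxazaborolidinium-catalysed Diels–Alder reactions of 2-cycloalkenones and Lewis-acid-promoted Diels–Alder reactions of cyclobut-2-enone with oxygenated dienes. The cyclohexene ring is closed by intermolecular [4+2] annulation through a six-membered transition state, and the cis fusion at C1/C6 follows from suprafacial addition to the ring-locked cis alkene. C5 relative to C6 is set by the endo transition state (carbonyl under the diene) together with the (E) enol ether geometry, which places C5–O cis to C6–C8; the absolute configuration is set by the catalyst, whose aryl groups shield one face of the bound enone. The step needs regio-, endo- and facial selectivity: regiochemistry is secured by the large HOMO coefficient at the unsubstituted diene terminus C2 (the oxygen donor at C5 outweighs the C4 methyl), which bonds to the β-carbon C1; endo selectivity by secondary orbital overlap with the planar four-membered enone; facial selectivity by the catalyst.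

**Step 5**
Reactants: 6 bicyclic ketone
Product: 7 (3aR,7R,7aS)-7-(tert-butyldimethylsilyloxy)-6-methyl-3a,4,7,7a-tetrahydro-1-benzofuran-2(3H)-one
Conditions: 30% aq. H2O2, AcOH, NaOAc, 0–5 °C
Reagents that add atoms: hydrogen peroxide OO
Why: Baeyer–Villiger oxidation driven by release of four-ring strain, in which the more substituted ring-fusion carbon C6 migrates to oxygen with retention so that C6–C8 becomes C6–O on the same face; H2O2 in AcOH at low temperature should not epoxidise the unactivated alkene or cleave the silyl ether.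

**Step 6**
Reactants: 7 γ-lactone
Product: 8 2-[(1R,5R,6S)-5-(tert-butyldimethylsilyloxy)-6-hydroxy-4-methylcyclohex-3-en-1-yl]-N-methoxy-N-methylacetamide
Conditions: MeNH(OMe)·HCl, AlMe3, CH2Cl2, 0 °C → rt
Reagents that add atoms: N,O-dimethylhydroxylamine hydrochloride CNOC.Cl
Why: Weinreb aminolysis of the lactone by the aluminium amide made in the flask from AlMe3 opens the ring at the acyl carbon, touches no stereocentre and frees the C6 hydroxyl.

**Step 7**
Reactants: 8 hydroxy Weinreb amide
Product: 9 2-[(1R,5R,6S)-5-(tert-butyldimethylsilyloxy)-4-methyl-6-(triethylsilyloxy)cyclohex-3-en-1-yl]-N-methoxy-N-methylacetamide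
Conditions: TESOTf, 2,6-lutidine, CH2Cl2, −78 °C
Reagents that add atoms: triethylsilyl trifluoromethanesulfonate CC[Si](CC)(CC)OS(=O)(=O)C(F)(F)F
Why: silyl ether formation with the reactive triflate caps the hindered C6 hydroxyl at low temperature before it can relactonise, and a triethylsilyl ether is chosen because it can later be cleaved beside the tert-butyldimethylsilyl ether at C5.

**Step 8**
Reactants: 9 silylated Weinreb amide
Product: 10 2-[(1R,5R,6S)-5-(tert-butyldimethylsilyloxy)-4-methyl-6-(triethylsilyloxy)cyclohex-3-en-1-yl]acetaldehyde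
Conditions: i-Bu2AlH, THF, −78 °C; aq. KNaC4H4O6
Reagents that add atoms: none
Why: partial reduction of an N-methoxy-N-methylamide by i-Bu2AlH stops at the aldehyde level because the chelated aluminium adduct survives until aqueous work-up; silyl ethers and the alkene are inert.

**Step 9**
Reactants: 10 aldehyde
Product: 11 2-[(1R,5R,6S)-5-(tert-butyldimethylsilyloxy)-4-methyl-6-(triethylsilyloxy)cyclohex-3-en-1-yl]prop-2-enal
Conditions: 37% aq. CH2O, pyrrolidine (10 mol%), EtCO2H (10 mol%), i-PrOH, 45 °C
Reagents that add atoms: formaldehyde C=O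
Why: amine/carboxylic acid-catalysed Mannich condensation–elimination (organocatalytic α-methylenation of aldehydes) installs the exocyclic methylene C14 at C7, the only enolisable position, and the buffered medium should leave C1 and the silyl ethers untouched.

**Step 10**
Reactants: 12 3-hydroxy-3-methylbutan-2-one
Product: 13 3-methyl-3-(trimethylsilyloxy)butan-2-one
Conditions: TMSCl, imidazole, DMF, rt
Reagents that add atoms: chlorotrimethylsilane C[Si](C)(C)Cl
Why: standard silylation in which the small trimethylsilyl group masks the tertiary hydroxyl for the enolisation that follows.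

**Step 11**
Reactants: 13 3-methyl-3-(trimethylsilyloxy)butan-2-one; 11 enal
Product: 16 (8S)-β-hydroxy ketone (C8 hydroxyl; C10 ketone; C11 trimethylsilyl ether), via boron enolate 14 (not isolated), via boron aldolate 15 (not isolated)
Conditions: 13 (slight excess over the borane), (+)-Ipc2BCl, Et3N, Et2O, 0 °C; then 11, −78 → −20 °C; then H2O2, pH 7 buffer, MeOH, 0 °C
Reagents that add atoms: none
Why: diisopinocampheylboron-mediated methyl ketone aldol (Paterson aldol): (+)-Ipc2BCl and Et3N enolise the only enolisable side of 13, and the unsubstituted boron enolate adds 1,2 to the enal through a cyclic transition state whose facial preference is opposite to that of (Z)-enolates of ethyl ketones carrying the same ligands, so that the isopinocampheyl groups derived from (−)-α-pinene direct attack onto the si face of the aldehyde and set C8 as (S) under reagent control (the minor C8 epimer is a diastereomer and separable).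

**Step 12**
Reactants: 16 (8S)-β-hydroxy ketone
Product: 18 (8S,10R)-syn-1,3-diol, via diethylboron chelate 17 (not isolated)
Conditions: Et2BOMe, THF/MeOH (4:1), −78 °C; NaBH4, −78 °C; then AcOH, repeated MeOH co-evaporation
Reagents that add atoms: none
Why: Narasaka–Prasad reduction: Et2BOMe ties the C8 hydroxyl and the C10 ketone into a six-membered boron chelate and external hydride adds axially to its half-chair, which gives the 1,3-syn diol and so sets C10 as (R) from C8.

**Step 13**
Reactants: 18 syn-diol
Product: 20 C10/C11 acetonide with free C6 and C8 hydroxyls, via tetraol 19 (not isolated)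
Conditions: PPTS, MeOH, rt; solvent exchange; Me2C(OMe)2, acetone, PPTS, rt; aq. NaHCO3
Reagents that add atoms: 2,2-dimethoxypropane COC(C)(C)OC
Why: acid-catalysed methanolysis removes the labile trimethylsilyl and triethylsilyl ethers while the secondary tert-butyldimethylsilyl ether stays, and ketalisation with acetone under equilibrating conditions should select the five-membered dioxolane across the vicinal C10/C11 diol over the 2,2-dimethyl-1,3-dioxane across C8/C10 (axial methyl penalty), the 1,4-related C6 and C8 hydroxyls being unable to form a cyclic ketal.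

**Step 14**
Reactants: 20 acetonide diol; 21 angelic acid
Product: 23 C6,C8-bis-angelate, via mixed anhydride 22 (not isolated)
Conditions: 21 (excess, at least 2 equiv are consumed), 2,4,6-Cl3C6H2COCl, Et3N, toluene, rt; then 20, 80 °C
Reagents that add atoms: angelic acid, second equivalent (the same compound as 21, one acyl group for each hydroxyl) C/C=C(/C)C(=O)O
Why: Yamaguchi-type esterification through the 2,4,6-trichlorobenzoyl mixed anhydride, run without a nucleophilic catalyst so that the (Z)-acyl group is not isomerised to the tiglate by conjugate addition–elimination; two equivalents of the mixed anhydride acylate the two free secondary hydroxyls, each at the less hindered angeloyl carbonyl, with retention at C6 and C8.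

**Step 15**
Reactants: 23 bis-angelate
Product: 24 C5 alcohol
Conditions: HF·pyridine, pyridine, THF, 0 °C → rt
Reagents that add atoms: none
Why: fluoride-mediated desilylation under buffered, non-basic conditions removes the allylic secondary silyl ether while esters and ketal survive and 1,2-acyl migration from O6 to O5 is not promoted.

**Step 16**
Reactants: 24 C5 alcohol
Product: 25 epoxy alcohol (3,4-epoxide cis to the C5 hydroxyl)
Conditions: VO(acac)2 (cat.), t-BuOOH, CH2Cl2, 0 °C → rt
Reagents that add atoms: tert-butyl hydroperoxide CC(C)(C)OO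
Why: vanadium-catalysed hydroxyl-directed epoxidation delivers oxygen to the allylic C3=C4 alkene on the face of the C5 hydroxyl, which sets C3 and C4 with the oxirane cis to C5–O; the other alkenes are electron-poor or lack a free allylic hydroxyl.

**Step 17**
Reactants: 25 epoxy alcohol
Product: 26 epoxy acetate
Conditions: Ac2O, pyridine, DMAP (cat.), CH2Cl2, rt
Reagents that add atoms: acetic anhydride CC(=O)OC(C)=O
Why: DMAP-catalysed acetylation of the only free hydroxyl; no stereocentre is affected.

**Step 18**
Reactants: 26 epoxy acetate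
Product: 27 chlorohydrin acetonide
Conditions: LiCl, AcOH, THF, rt → 40 °C
Reagents that add atoms: lithium chloride [Li+].[Cl-]
Why: acid-assisted SN2 opening of the epoxide by chloride (LiCl/AcOH halohydrin formation): chloride attacks the secondary C3 anti to the oxirane with inversion, in the trans-diaxial (Fürst–Plattner) mode through the conformer that keeps the C1 side chain equatorial, while attack at the quaternary C4 is disfavoured sterically and by the electron-withdrawing C5 acetoxy group, so that Cl at C3 ends trans to the tertiary hydroxyl retained at C4.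

**Step 19**
Reactants: 27 chlorohydrin acetonide
Product: 28 CNP0223769.1
Conditions: AcOH/H2O (4:1), 45 °C
Reagents that add atoms: none
Why: mild aqueous-acid hydrolysis of the isopropylidene ketal releases the C10/C11 diol; the esters, the chlorohydrin and the 1,1-disubstituted alkene should tolerate dilute acetic acid.

**Compound list**
1 | 3-oxocyclobutane-1-carboxylic acid | O=C1CC(C1)C(=O)O | starting material
2 | 3-bromocyclobutan-1-one | O=C1CC(Br)C1 | intermediate
3 | cyclobut-2-en-1-one | O=C1C=CC1 | intermediate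
4 | (E)-2-methylbut-2-enal (tiglaldehyde) | C/C=C(\C)C=O | starting material
5 | (E)-1-(tert-butyldimethylsilyloxy)-2-methylbuta-1,3-diene | C=C/C(C)=C/O[Si](C)(C)C(C)(C)C | intermediate
6 | (1R,5S,6S)-5-(tert-butyldimethylsilyloxy)-4-methylbicyclo[4.2.0]oct-3-en-7-one (all-cis) | O=C1C[C@H]2CC=C(C)[C@@H](O[Si](C)(C)C(C)(C)C)[C@@H]12 | intermediate
7 | (3aR,7R,7aS)-7-(tert-butyldimethylsilyloxy)-6-methyl-3a,4,7,7a-tetrahydro-1-benzofuran-2(3H)-one | O=C1C[C@H]2CC=C(C)[C@@H](O[Si](C)(C)C(C)(C)C)[C@H]2O1 | intermediate
8 | 2-[(1R,5R,6S)-5-(tert-butyldimethylsilyloxy)-6-hydroxy-4-methylcyclohex-3-en-1-yl]-N-methoxy-N-methylacetamide | CON(C)C(=O)C[C@H]1CC=C(C)[C@@H](O[Si](C)(C)C(C)(C)C)[C@H]1O | intermediate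
9 | 2-[(1R,5R,6S)-5-(tert-butyldimethylsilyloxy)-4-methyl-6-(triethylsilyloxy)cyclohex-3-en-1-yl]-N-methoxy-N-methylacetamide | CON(C)C(=O)C[C@H]1CC=C(C)[C@@H](O[Si](C)(C)C(C)(C)C)[C@H]1O[Si](CC)(CC)CC | intermediate
10 | 2-[(1R,5R,6S)-5-(tert-butyldimethylsilyloxy)-4-methyl-6-(triethylsilyloxy)cyclohex-3-en-1-yl]acetaldehyde | O=CC[C@H]1CC=C(C)[C@@H](O[Si](C)(C)C(C)(C)C)[C@H]1O[Si](CC)(CC)CC | intermediate
11 | 2-[(1R,5R,6S)-5-(tert-butyldimethylsilyloxy)-4-methyl-6-(triethylsilyloxy)cyclohex-3-en-1-yl]prop-2-enal | C=C(C=O)[C@H]1CC=C(C)[C@@H](O[Si](C)(C)C(C)(C)C)[C@H]1O[Si](CC)(CC)CC | intermediate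
12 | 3-hydroxy-3-methylbutan-2-one | CC(=O)C(C)(C)O | starting material
13 | 3-methyl-3-(trimethylsilyloxy)butan-2-one | CC(=O)C(C)(C)O[Si](C)(C)C | intermediate
14 | bis(isopinocampheyl)boron enolate of 13 (ligands from (−)-α-pinene) | C=C(OB([C@H]1C[C@H]2C[C@@H]([C@@H]1C)C2(C)C)[C@H]1C[C@H]2C[C@@H]([C@@H]1C)C2(C)C)C(C)(C)O[Si](C)(C)C | intermediate (not isolated)
15 | bis(isopinocampheyl)boron aldolate of 16 (boron on the C8 oxygen) | C=C([C@H](CC(=O)C(C)(C)O[Si](C)(C)C)OB([C@H]2C[C@H]3C[C@@H]([C@@H]2C)C3(C)C)[C@H]2C[C@H]3C[C@@H]([C@@H]2C)C3(C)C)[C@H]1CC=C(C)[C@@H](O[Si](C)(C)C(C)(C)C)[C@H]1O[Si](CC)(CC)CC | intermediate (not isolated)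
16 | (5S)-6-[(1R,5R,6S)-5-(tert-butyldimethylsilyloxy)-4-methyl-6-(triethylsilyloxy)cyclohex-3-en-1-yl]-5-hydroxy-2-methyl-2-(trimethylsilyloxy)hept-6-en-3-one | C=C([C@H](CC(=O)C(C)(C)O[Si](C)(C)C)O)[C@H]1CC=C(C)[C@@H](O[Si](C)(C)C(C)(C)C)[C@H]1O[Si](CC)(CC)CC | intermediate
17 | O8-diethylboron derivative of 16 (ketone oxygen coordinated to boron) | C=C([C@H](CC(=O)C(C)(C)O[Si](C)(C)C)OB(CC)CC)[C@H]1CC=C(C)[C@@H](O[Si](C)(C)C(C)(C)C)[C@H]1O[Si](CC)(CC)CC | intermediate (not isolated)
18 | (3R,5S)-6-[(1R,5R,6S)-5-(tert-butyldimethylsilyloxy)-4-methyl-6-(triethylsilyloxy)cyclohex-3-en-1-yl]-2-methyl-2-(trimethylsilyloxy)hept-6-ene-3,5-diol | C=C([C@H](C[C@@H](O)C(C)(C)O[Si](C)(C)C)O)[C@H]1CC=C(C)[C@@H](O[Si](C)(C)C(C)(C)C)[C@H]1O[Si](CC)(CC)CC | intermediate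
19 | (3R,5S)-6-[(1R,5R,6S)-5-(tert-butyldimethylsilyloxy)-6-hydroxy-4-methylcyclohex-3-en-1-yl]-2-methylhept-6-ene-2,3,5-triol | C=C([C@H](C[C@@H](O)C(C)(C)O)O)[C@H]1CC=C(C)[C@@H](O[Si](C)(C)C(C)(C)C)[C@H]1O | intermediate (not isolated)
20 | (2S)-3-[(1R,5R,6S)-5-(tert-butyldimethylsilyloxy)-6-hydroxy-4-methylcyclohex-3-en-1-yl]-1-[(4R)-2,2,5,5-tetramethyl-1,3-dioxolan-4-yl]but-3-en-2-ol | C=C([C@H](C[C@H]2OC(C)(C)OC2(C)C)O)[C@H]1CC=C(C)[C@@H](O[Si](C)(C)C(C)(C)C)[C@H]1O | intermediate
21 | angelic acid, (Z)-2-methylbut-2-enoic acid | C/C=C(/C)C(=O)O | starting material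
22 | (Z)-2-methylbut-2-enoic 2,4,6-trichlorobenzoic anhydride | C/C=C(/C)C(=O)OC(=O)c1c(Cl)cc(Cl)cc1Cl | intermediate (not isolated)
23 | 6-O,8-O-bis[(Z)-2-methylbut-2-enoyl] derivative of 20 (C5 silyl ether, C10/C11 acetonide) | C=C([C@H](C[C@H]2OC(C)(C)OC2(C)C)OC(=O)/C(C)=C\C)[C@H]1CC=C(C)[C@@H](O[Si](C)(C)C(C)(C)C)[C@H]1OC(=O)/C(C)=C\C | intermediate
24 | C5 alcohol: 23 without the silyl group | C=C([C@H](C[C@H]2OC(C)(C)OC2(C)C)OC(=O)/C(C)=C\C)[C@H]1CC=C(C)[C@@H](O)[C@H]1OC(=O)/C(C)=C\C | intermediate
25 | 3,4-epoxide of 24, oxirane on the face of the C5 hydroxyl | C=C([C@H](C[C@H]2OC(C)(C)OC2(C)C)OC(=O)/C(C)=C\C)[C@H]1C[C@H]3O[C@@]3(C)[C@@H](O)[C@H]1OC(=O)/C(C)=C\C | intermediate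
26 | 5-O-acetate of 25 | C=C([C@H](C[C@H]2OC(C)(C)OC2(C)C)OC(=O)/C(C)=C\C)[C@H]1C[C@H]3O[C@@]3(C)[C@@H](OC(C)=O)[C@H]1OC(=O)/C(C)=C\C | intermediate
27 | 10,11-O-isopropylidene derivative of the target (3-chloro-4-hydroxy, Cl trans to OH) | C=C([C@H](C[C@H]2OC(C)(C)OC2(C)C)OC(=O)/C(C)=C\C)[C@H]1C[C@H](Cl)[C@@](C)(O)[C@@H](OC(C)=O)[C@H]1OC(=O)/C(C)=C\C | intermediate
28 | CNP0223769.1, (1R,3S,4S,5S,6S,8S,10R) in the numbering used here | C=C([C@H](C[C@@H](O)C(C)(C)O)OC(=O)/C(C)=C\C)[C@H]1C[C@H](Cl)[C@@](C)(O)[C@@H](OC(C)=O)[C@H]1OC(=O)/C(C)=C\C | target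

**Step count**
Total: 19 steps. Longest linear sequence: 17 steps (steps 1, 2, 4–9, 11–19, from compound 1); steps 3 and 10 are one-step side branches.

**Steps most likely to fail, with fallbacks**

Step 4. The strained dienophile may be lost by acid-induced oligomerisation, or facial discrimination by the chiral acid may be poor. The fallback keeps the same cycloaddition but takes the absolute configuration from a resolution. It sets out from compounds 3 and 5 and returns at compound 8.
- ZnCl2 in CH2Cl2 promotes the same endo [4+2] and gives 6 together with its enantiomer, the (1S,5R,6R) ketone F1.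
- Oxidation as in step 5 gives 7 together with the enantiomeric lactone F2.
- Aminolysis as in step 6 gives 8 together with the enantiomeric hydroxy amide F3.
- Esterification of this racemate with (S)-methoxy(phenyl)acetic acid (DCC, DMAP, CH2Cl2) gives two diastereomers, the ester of 8, O-methylmandelate F4, and the ester of the antipode, O-methylmandelate F5, which are separated on silica.
- F4 is cleaved with K2CO3 in MeOH to return compound 8; any lactone 7 formed re-enters at step 6.

Step 11. Facial selectivity may be poor if the resident ring stereocentres oppose the boron reagent. The fallback replaces the stoichiometric chiral enolate by a catalyst-controlled Mukaiyama aldol with an open transition state. It sets out from compounds 13 and 11 and returns at compound 16.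
- Ketone 13 is converted (TMSOTf, Et3N, CH2Cl2, 0 °C) into the enol silane 3-methyl-2,3-bis(trimethylsilyloxy)but-1-ene F6.
- F6 adds to enal 11 under SiCl4 with a catalytic chiral binaphthyldiamine-derived bisphosphoramide (the enantiomer that gives si-face attack), i-Pr2NEt, CH2Cl2, −78 °C, to give the trichlorosilyl aldolate F7.
- Aqueous KF/NaHCO3 work-up releases compound 16.

Step 13. The silyl ethers may not be discriminated cleanly, or the ketal may close across C8/C10 instead of C10/C11. The fallback removes the ambiguity by masking C8 before C10 becomes a carbinol. It sets out from compound 16 and returns at compound 20.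
- The C8 hydroxyl is silylated (TESOTf, 2,6-lutidine, CH2Cl2, −78 °C) to the bis(triethylsilyl) ketone F8.
- The C10 ketone is reduced under reagent control (Corey–Bakshi–Shibata reduction, (S)-2-methyl-CBS-oxazaborolidine, catecholborane, toluene, −40 °C; the tert-alkyl group acts as the large substituent) to the (10R) alcohol F9.
- K2CO3 in MeOH at 0 °C removes only the tertiary trimethylsilyl ether and gives the C10,C11 diol F10, which has no other free hydroxyl.
- 2-Methoxypropene with catalytic PPTS in CH2Cl2 closes the acetonide bis(triethylsilyl) ether F11.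
- HF·pyridine in THF/pyridine at 0 °C cleaves both triethylsilyl ethers beside the tert-butyldimethylsilyl ether and gives compound 20.

**Further compounds**
F1 | step 4 | (1S,5R,6R)-5-(tert-butyldimethylsilyloxy)-4-methylbicyclo[4.2.0]oct-3-en-7-one (enantiomer of 6) | O=C1C[C@@H]2CC=C(C)[C@H](O[Si](C)(C)C(C)(C)C)[C@H]12
F2 | step 4 | (3aS,7S,7aR)-7-(tert-butyldimethylsilyloxy)-6-methyl-3a,4,7,7a-tetrahydro-1-benzofuran-2(3H)-one (enantiomer of 7) | O=C1C[C@@H]2CC=C(C)[C@H](O[Si](C)(C)C(C)(C)C)[C@@H]2O1
F3 | step 4 | 2-[(1S,5S,6R)-5-(tert-butyldimethylsilyloxy)-6-hydroxy-4-methylcyclohex-3-en-1-yl]-N-methoxy-N-methylacetamide (enantiomer of 8) | CON(C)C(=O)C[C@@H]1CC=C(C)[C@H](O[Si](C)(C)C(C)(C)C)[C@@H]1O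
F4 | step 4 | (S)-methoxy(phenyl)acetate ester of 8 at the C6 oxygen | CON(C)C(=O)C[C@H]1CC=C(C)[C@@H](O[Si](C)(C)C(C)(C)C)[C@H]1OC(=O)[C@@H](OC)c1ccccc1
F5 | step 4 | (S)-methoxy(phenyl)acetate ester of the enantiomer of 8 | CON(C)C(=O)C[C@@H]1CC=C(C)[C@H](O[Si](C)(C)C(C)(C)C)[C@@H]1OC(=O)[C@@H](OC)c1ccccc1
F6 | step 11 | 3-methyl-2,3-bis(trimethylsilyloxy)but-1-ene | C=C(O[Si](C)(C)C)C(C)(C)O[Si](C)(C)C
F7 | step 11 | O8-trichlorosilyl derivative of 16 | C=C([C@H](CC(=O)C(C)(C)O[Si](C)(C)C)O[Si](Cl)(Cl)Cl)[C@H]1CC=C(C)[C@@H](O[Si](C)(C)C(C)(C)C)[C@H]1O[Si](CC)(CC)CC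
F8 | step 13 | O8-triethylsilyl ether of 16 | C=C([C@H](CC(=O)C(C)(C)O[Si](C)(C)C)O[Si](CC)(CC)CC)[C@H]1CC=C(C)[C@@H](O[Si](C)(C)C(C)(C)C)[C@H]1O[Si](CC)(CC)CC
F9 | step 13 | (10R)-alcohol from F8 (O8 and O6 triethylsilyl, O11 trimethylsilyl, O5 tert-butyldimethylsilyl) | C=C([C@H](C[C@@H](O)C(C)(C)O[Si](C)(C)C)O[Si](CC)(CC)CC)[C@H]1CC=C(C)[C@@H](O[Si](C)(C)C(C)(C)C)[C@H]1O[Si](CC)(CC)CC
F10 | step 13 | C10,C11 diol from F9 | C=C([C@H](C[C@@H](O)C(C)(C)O)O[Si](CC)(CC)CC)[C@H]1CC=C(C)[C@@H](O[Si](C)(C)C(C)(C)C)[C@H]1O[Si](CC)(CC)CC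
F11 | step 13 | 6-O,8-O-bis(triethylsilyl) ether of 20 | C=C([C@H](C[C@H]2OC(C)(C)OC2(C)C)O[Si](CC)(CC)CC)[C@H]1CC=C(C)[C@@H](O[Si](C)(C)C(C)(C)C)[C@H]1O[Si](CC)(CC)CC
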